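**Strategy.** Ring A (C1–C5, C10) is obtained by contraction of a cycloheptane in which C20 is still a ring atom between C10 and C1. The key step is a Lewis-acid Meinwald (semipinacol) rearrangement of a 10β,20β-epoxide: because C10 is benzylic to ring C (bonded to C9), the C10–O bond ionises and the ring bond C20–C1 shifts to C10. One operation closes ring A, sets the quaternary stereocentre C10 and extrudes C20 as the β-aldehyde, the future lactone carbonyl. The precursor is a 6-6-7 tricycle (ring C arene, ring B, cycloheptene oxide) with C4 and C5 in place. A Δ6-epoxide then gives the 7,20-lactone and the 6α-hydroxyl, and ring C is oxidised to the hydroxyquinone.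

Key step: step 13

Remark: atoms keep abietane numbers throughout (C18 = 4α-CH3, C19 = 4β-CH2O, C20 = carbon on C10). 3-Methylcyclohept-2-en-1-one (5) and ClCH2SiMe2(Oi-Pr) are taken as catalogue compounds.

**Route**

Step 1
Reactants: 1 1,2,4-trimethoxybenzene
Product: 3 2-(2,3,6-trimethoxyphenyl)propan-2-ol, via aryllithium 2 (not isolated)
Conditions: n-BuLi, THF, 0 °C to rt; then acetone, −78 °C to rt
Reagents that add atoms: acetone, CC(C)=O
Why: Directed ortho-lithiation removes the most acidic C–H, the one between the 2- and 4-methoxy groups, and the aryllithium adds 1,2 to acetone.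

Step 2
Reactants: 3 2-(2,3,6-trimethoxyphenyl)propan-2-ol
Product: 4 1,2,4-trimethoxy-3-(propan-2-yl)benzene
Conditions: Et3SiH, CF3CO2H, CH2Cl2, 0 °C to rt
Reagents that add atoms: none
Why: Ionic hydrogenation: the tertiary benzylic alcohol ionises in acid and the cation is reduced by the silane.

Step 3
Reactants: 5 3-methylcyclohept-2-en-1-one
Product: 6 (3S)-3-{[dimethyl(propan-2-yloxy)silyl]methyl}-3-methylcycloheptan-1-one
Conditions: (i-PrO)Me2SiCH2MgCl (made from ClCH2SiMe2(Oi-Pr) and Mg, THF), Cu(OTf)2 (3 mol %), chiral imidazolinium chloride as N-heterocyclic carbene precursor (4 mol %), Et2O, 0 °C; NH4Cl (aq)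
Reagents that add atoms: [dimethyl(propan-2-yloxy)silyl]methylmagnesium chloride, CC(C)O[Si](C)(C)C[Mg]Cl
Why: Copper-catalysed asymmetric conjugate addition of a Grignard reagent to a β-substituted cycloalkenone, in which the chiral carbene–copper complex selects the enone face and sets the quaternary C4, the silylmethyl group being a masked hydroxymethyl (C19).

Step 4
Reactants: 6 (3S)-3-{[dimethyl(propan-2-yloxy)silyl]methyl}-3-methylcycloheptan-1-one
Product: 7 (3S)-3-(hydroxymethyl)-3-methylcycloheptan-1-one
Conditions: H2O2 (30 %), KF, KHCO3, THF/MeOH, rt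
Reagents that add atoms: hydrogen peroxide, OO
Why: Tamao–Fleming oxidation converts the C–Si bond of the alkoxysilane into C–OH and leaves the ketone untouched.

Step 5
Reactants: 7 (3S)-3-(hydroxymethyl)-3-methylcycloheptan-1-one
Product: 8 [(1S)-1-methyl-3-oxocycloheptyl]methyl 2-bromoacetate
Conditions: BrCH2COBr, pyridine, CH2Cl2, 0 °C
Reagents that add atoms: bromoacetyl bromide, O=C(Br)CBr
Why: O-Acylation of the primary alcohol hangs the C6–C7 unit on the C19 oxygen as a temporary tether.

Step 6
Reactants: 8 [(1S)-1-methyl-3-oxocycloheptyl]methyl 2-bromoacetate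
Product: 9 cis-fused keto δ-lactone (ring O–C19–C4–C5–C6–C7(=O) on the cycloheptanone; H5 cis to the C4 methyl)
Conditions: KOt-Bu, THF (high dilution), −40 to 0 °C
Reagents that add atoms: none
Why: Intramolecular enolate alkylation (6-exo-tet): the enolates equilibrate and only the C5 enolate can reach CH2Br, and attack from the tether face makes the lactone cis-fused, so C6 ends cis to C19.

Step 7
Reactants: 9 cis-fused keto δ-lactone
Product: 11 alkenyl triflate of the keto lactone (C10(OTf)=C20), via potassium enolate 10 (not isolated)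
Conditions: KN(SiMe3)2, THF, −78 °C; then PhNTf2, −78 to 0 °C
Reagents that add atoms: N-phenylbis(trifluoromethanesulfonimide), O=S(=O)(N(c1ccccc1)S(=O)(=O)C(F)(F)F)C(F)(F)F
Why: Kinetic deprotonation at the unhindered C20 methylene and O-triflation fix the C10=C20 position of the later styrene.

Step 8
Reactants: 11 alkenyl triflate of the keto lactone
Product: 12 lactol (C7 hemiacetal; both anomers)
Conditions: i-Bu2AlH (1.1 equiv), CH2Cl2, −78 °C; aqueous potassium sodium tartrate
Reagents that add atoms: none
Why: Partial reduction of a lactone to the lactol at low temperature; the alkenyl triflate is inert to the hydride.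

Step 9
Reactants: 12 lactol; 4 1,2,4-trimethoxy-3-(propan-2-yl)benzene
Product: 14 alkenyl triflate alcohol (C5 carries the CH2CH2-aryl chain C6–C7–C8; C4 carries CH3 and CH2OH), via aryl tetrahydropyran 13 (not isolated)
Conditions: BF3·OEt2, CH2Cl2, −40 to 0 °C; then Et3SiH, CF3CO2H, 0 °C to rt; NaHCO3, MeOH/H2O
Reagents that add atoms: none
Why: Friedel–Crafts C-arylation of the lactol-derived oxocarbenium ion at C8 (para to the 2-methoxy and ortho to the 4-methoxy group of 4), then ionic hydrogenolysis of the electron-rich benzylic C7–O bond, which frees the C19 alcohol.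

Step 10
Reactants: 14 alkenyl triflate alcohol
Product: 15 tricyclic styrene alcohol (ring C arene; ring B; seven-membered ring with C10=C20; 5α-H; 19-OH)
Conditions: Pd(OAc)2 (10 mol %), PCy3·HBF4 (20 mol %), K2CO3, t-BuCO2H (30 mol %), DMA, 110 °C
Reagents that add atoms: none
Why: Palladium-catalysed intramolecular direct C–H alkenylation of an arene by an alkenyl triflate (carboxylate-assisted metalation); C9–H is the only aromatic C–H, so six-membered ring B closes there.

Step 11
Reactants: 15 tricyclic styrene alcohol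
Product: 16 10β,20β-epoxy alcohol
Conditions: VO(acac)2 (5 mol %), t-BuOOH, CH2Cl2, 0 °C to rt
Reagents that add atoms: tert-butyl hydroperoxide, CC(C)(C)OO
Why: Hydroxyl-directed vanadium-catalysed epoxidation: the β-oriented 19-OH binds the metal peroxide and delivers oxygen to the β face of C10=C20, setting C10 and C20.

Step 12
Reactants: 16 10β,20β-epoxy alcohol
Product: 17 10β,20β-epoxy 19-benzyl ether
Conditions: NaH, BnBr, Bu4NI, THF, 0 °C to rt
Reagents that add atoms: benzyl bromide, BrCc1ccccc1
Why: Williamson etherification; the alkoxide cannot open the epoxide because both lie on the same face.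

Step 13
Reactants: 17 10β,20β-epoxy 19-benzyl ether
Product: 18 19-benzyloxy-11,12,14-trimethoxyabieta-8,11,13-trien-20-al (5α-H; 10β-CHO)
Conditions: BF3·OEt2 (0.5 equiv), CH2Cl2, −78 °C
Reagents that add atoms: none
Why: Meinwald (semipinacol) rearrangement: BF3 binds the epoxide oxygen, the benzylic C10–O bond ionises with help of the electron-rich arene at C9, and the ring bond C20–C1 migrates to C10 while C20 becomes the aldehyde carbon. The closest known reaction type is the Lewis-acid ring contraction of 1-arylcycloalkene oxides to 1-arylcycloalkanecarbaldehydes. Ring A (C10, C1–C5) is closed by this 1,2-alkyl shift, that is by ring contraction 7 → 6 with the new bond C1–C10, not by a cyclisation. C10 is the only new stereocentre and is controlled by the epoxide of step 11: C1 enters anti to the leaving oxygen, so the 10β,20β-epoxide should give the 20β-aldehyde cis to C19 and the trans A/B junction. The step needs alkyl shift to win over hydride shift (C20 ketone) and over loss of H5; in the β-epoxide the C20–C1 bond already lies on the α face anti to C10–O and away from C4, whereas C20–H can align only if the seven-membered ring twists C1 towards the crowded β face. Trapping of the cation by the C19 oxygen is blocked by the benzyl ether.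

Step 14
Reactants: 18 19-benzyloxy-11,12,14-trimethoxyabieta-8,11,13-trien-20-al
Product: 19 19-benzyloxy-11,12,14-trimethoxyabieta-6,8,11,13-tetraen-20-al
Conditions: DDQ, 1,4-dioxane (dry), rt to 60 °C
Reagents that add atoms: none
Why: DDQ dehydrogenation: hydride abstraction from benzylic C7 (cation stabilised by the para 12-methoxy group) and loss of H6 should give the Δ6 styrene, as is usual for electron-rich abietatrienes.

Step 15
Reactants: 19 19-benzyloxy-11,12,14-trimethoxyabieta-6,8,11,13-tetraen-20-al
Product: 20 19-benzyloxy-11,12,14-trimethoxyabieta-6,8,11,13-tetraen-20-oic acid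
Conditions: NaClO2, NaH2PO4, 2-methylbut-2-ene (excess), t-BuOH/H2O, rt
Reagents that add atoms: sodium chlorite, [Na+].[O-]Cl=O
Why: Pinnick oxidation of the non-enolisable aldehyde, with the alkene scavenger removing HOCl so that styrene and arene survive.

Step 16
Reactants: 20 19-benzyloxy-11,12,14-trimethoxyabieta-6,8,11,13-tetraen-20-oic acid
Product: 22 19-benzyloxy-6α-hydroxy-11,12,14-trimethoxyabieta-8,11,13-trien-20,7β-olide, via 6α,7α-epoxy acid 21 (not isolated)
Conditions: m-CPBA, CH2Cl2, 0 °C to rt
Reagents that add atoms: 3-chloroperoxybenzoic acid, OOC(=O)c1cccc(Cl)c1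
Why: Prilezhaev epoxidation from the α face (the β face is blocked by the axial C19 and C20 groups) and opening of the epoxide at benzylic C7 by the C20 acid from the β face with inversion, the para 12-methoxy group making C7–O the bond that ionises, so the δ-lactone forms and the 6α-hydroxyl remains.

Step 17
Reactants: 22 19-benzyloxy-6α-hydroxy-11,12,14-trimethoxyabieta-8,11,13-trien-20,7β-olide
Product: 23 19-benzyloxy-6α-hydroxy-12-methoxy-11,14-dioxoabieta-8,12-dien-20,7β-olide
Conditions: (NH4)2Ce(NO3)6, MeCN/H2O, 0 °C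
Reagents that add atoms: water, O
Why: Oxidative demethylation of the para-dimethoxy pair (C11, C14) by tetravalent cerium gives the para-quinone and leaves the 12-methoxy group as a vinylogous ester.

Step 18
Reactants: 23 19-benzyloxy-6α-hydroxy-12-methoxy-11,14-dioxoabieta-8,12-dien-20,7β-olide
Product: 24 6α,12,19-trihydroxy-11,14-dioxoabieta-8,12-dien-20,7β-olide (target)
Conditions: BCl3, pentamethylbenzene, CH2Cl2, −78 to 0 °C; then H2O
Reagents that add atoms: none
Why: Lewis-acid ether cleavage: BCl3 removes the benzyl group (cation trapped by pentamethylbenzene) and, by chelation to the C11 carbonyl, the vinylogous methyl ester at C12, while the hindered lactone, now next to an electron-poor quinone, should survive.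

**Compound list**

1 | 1,2,4-trimethoxybenzene | COc1ccc(OC)c(OC)c1 | starting material
2 | (2,3,6-trimethoxyphenyl)lithium | [Li]c1c(OC)ccc(OC)c1OC | intermediate (not isolated)
3 | 2-(2,3,6-trimethoxyphenyl)propan-2-ol | CC(C)(O)c1c(OC)ccc(OC)c1OC | intermediate
4 | 1,2,4-trimethoxy-3-(propan-2-yl)benzene | CC(C)c1c(OC)ccc(OC)c1OC | intermediate
5 | 3-methylcyclohept-2-en-1-one | CC1=CC(=O)CCCC1 | starting material
6 | (3S)-3-{[dimethyl(propan-2-yloxy)silyl]methyl}-3-methylcycloheptan-1-one | O=C1C[C@@](C)(C[Si](C)(C)OC(C)C)CCCC1 | intermediate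
7 | (3S)-3-(hydroxymethyl)-3-methylcycloheptan-1-one | O=C1C[C@@](C)(CO)CCCC1 | intermediate
8 | [(1S)-1-methyl-3-oxocycloheptyl]methyl 2-bromoacetate | O=C1C[C@@](C)(COC(=O)CBr)CCCC1 | intermediate
9 | cis-fused keto δ-lactone (H5 cis to C4 methyl) | O=C1[C@H]2CC(=O)OC[C@@]2(C)CCCC1 | intermediate
10 | potassium C10=C20 enolate of 9 | [K+].[O-]C1=CCCC[C@]2(C)COC(=O)C[C@H]12 | intermediate (not isolated)
11 | alkenyl triflate of the keto lactone (C10(OTf)=C20) | FC(F)(F)S(=O)(=O)OC1=CCCC[C@]2(C)COC(=O)C[C@H]12 | intermediate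
12 | lactol (C7 hemiacetal, both anomers) | OC1C[C@@H]2C(OS(=O)(=O)C(F)(F)F)=CCCC[C@]2(C)CO1 | intermediate
13 | C7-aryl tetrahydropyran (aryl = 2,4,5-trimethoxy-3-isopropylphenyl) | COc1cc(C2C[C@@H]3C(OS(=O)(=O)C(F)(F)F)=CCCC[C@]3(C)CO2)c(OC)c(C(C)C)c1OC | intermediate (not isolated)
14 | alkenyl triflate alcohol with 2-arylethyl chain at C5 | COc1cc(CC[C@@H]2C(OS(=O)(=O)C(F)(F)F)=CCCC[C@]2(C)CO)c(OC)c(C(C)C)c1OC | intermediate
15 | tricyclic styrene alcohol (C10=C20 in the seven-membered ring; 5α-H; 19-OH) | CC(C)c1c(OC)c(OC)c2c(c1OC)CC[C@@H]3C2=CCCC[C@]3(C)CO | intermediate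
16 | 10β,20β-epoxy alcohol | CC(C)c1c(OC)c(OC)c2c(c1OC)CC[C@@H]3[C@@]24O[C@@H]4CCC[C@]3(C)CO | intermediate
17 | 10β,20β-epoxy 19-benzyl ether | CC(C)c1c(OC)c(OC)c2c(c1OC)CC[C@@H]3[C@@]24O[C@@H]4CCC[C@]3(C)COCc5ccccc5 | intermediate
18 | 19-benzyloxy-11,12,14-trimethoxyabieta-8,11,13-trien-20-al | CC(C)c1c(OC)c(OC)c2c(c1OC)CC[C@@H]3[C@]2(C=O)CCC[C@]3(C)COCc4ccccc4 | intermediate
19 | 19-benzyloxy-11,12,14-trimethoxyabieta-6,8,11,13-tetraen-20-al | CC(C)c1c(OC)c(OC)c2c(c1OC)C=C[C@@H]3[C@]2(C=O)CCC[C@]3(C)COCc4ccccc4 | intermediate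
20 | 19-benzyloxy-11,12,14-trimethoxyabieta-6,8,11,13-tetraen-20-oic acid | CC(C)c1c(OC)c(OC)c2c(c1OC)C=C[C@@H]3[C@]2(C(=O)O)CCC[C@]3(C)COCc4ccccc4 | intermediate
21 | 6α,7α-epoxy acid | CC(C)c1c(OC)c(OC)c2c(c1OC)[C@@H]1O[C@@H]1[C@@H]3[C@]2(C(=O)O)CCC[C@]3(C)COCc4ccccc4 | intermediate (not isolated)
22 | 19-benzyloxy-6α-hydroxy-11,12,14-trimethoxyabieta-8,11,13-trien-20,7β-olide | CC(C)c1c(OC)c(OC)c2c(c1OC)[C@H]1OC(=O)[C@@]23CCC[C@](C)(COCc4ccccc4)[C@@H]3[C@H]1O | intermediate
23 | 19-benzyloxy-6α-hydroxy-12-methoxy-11,14-dioxoabieta-8,12-dien-20,7β-olide | CC(C)C1=C(OC)C(=O)C2=C(C1=O)[C@H]1OC(=O)[C@@]23CCC[C@](C)(COCc4ccccc4)[C@@H]3[C@H]1O | intermediate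
24 | 6α,12,19-trihydroxy-11,14-dioxoabieta-8,12-dien-20,7β-olide | CC(C)C1=C(O)C(=O)C2=C(C1=O)[C@H]1OC(=O)[C@@]23CCC[C@](C)(CO)[C@@H]3[C@H]1O | target

**Step count.** Total 18 steps. Longest linear sequence 16 steps (steps 3–18 from 5); the arene branch (steps 1–2) joins at step 9.

**Steps most likely to fail**

1. Step 13 (key step). Hydride may migrate instead of C1 to give the C20 ketone, H5 may be lost to an allylic alcohol, or a long-lived benzylic cation may change conformation and lose the stereochemical relay from the epoxide. Fallback, setting out from 17: the epoxide would be isomerised on purpose by hydride shift (Pd(OAc)2, PBu3, t-BuOH, reflux) to the α-aryl C20 ketone F1. An oxidative Favorskii-type ring contraction with the trivalent-iodine oxidant PhI(OAc)2 (H2SO4 cat., HC(OMe)3, MeOH) would then move C1 from C20 to C10 and give the 20-oic methyl ester F2. Reduction with i-Bu2AlH at −78 °C would return to 18. In this variant the C10 configuration rests only on the preference of C1 to shift on the face away from C4.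

2. Step 10. The alkenylpalladium may be reduced by β-hydride elimination from a palladium alkoxide of the free 19-OH, or metalation of the doubly flanked C9–H may be too slow. Fallback, setting out from 14: bromination of the last aromatic position (NBS, MeCN, 0 °C) would give the C9 aryl bromide F3. One-pot Miyaura borylation of the alkenyl triflate (PdCl2(dppf), B2pin2, KOAc, dioxane, 80 °C) to the alkenyl boronate F4, followed by intramolecular Suzuki coupling on adding K3PO4 and water at 100 °C, would return to 15. The C–H activation is thus replaced by coupling of two functionalised carbons.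

3. Step 3. Addition of the bulky silylmethyl nucleophile to the β,β-disubstituted cycloheptenone may be slow or poorly face-selective. Fallback, setting out from 5: Corey–Bakshi–Shibata reduction (oxazaborolidine enantiomer chosen for the R alcohol, BH3·SMe2) would give (R)-3-methylcyclohept-2-en-1-ol F5. Etherification (KH, ICH2SnBu3) would give the stannylmethyl ether F6. A [2,3]-Wittig–Still rearrangement (n-BuLi, THF, −78 °C) transfers the carbinol configuration suprafacially to C4 and would give (S)-(1-methylcyclohept-2-en-1-yl)methanol F7. Hydroboration–oxidation (9-BBN; NaOH, H2O2) would give the diol F8, and selective oxidation of the secondary alcohol (NaOCl, AcOH) would return to 7.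

Further compounds
F1 | step 13 | C20 ketone (10-H α-aryl cycloheptanone, 19-benzyl ether) | CC(C)c1c(OC)c(OC)c2c(c1OC)CC[C@@H]3C2C(=O)CCC[C@]3(C)COCc4ccccc4
F2 | step 13 | methyl 19-benzyloxy-11,12,14-trimethoxyabieta-8,11,13-trien-20-oate | CC(C)c1c(OC)c(OC)c2c(c1OC)CC[C@@H]3[C@]2(C(=O)OC)CCC[C@]3(C)COCc4ccccc4
F3 | step 10 | C9 aryl bromide of 14 | COc1c(Br)c(CC[C@@H]2C(OS(=O)(=O)C(F)(F)F)=CCCC[C@]2(C)CO)c(OC)c(C(C)C)c1OC
F4 | step 10 | alkenyl pinacol boronate of F3 | COc1c(Br)c(CC[C@@H]2C(B3OC(C)(C)C(C)(C)O3)=CCCC[C@]2(C)CO)c(OC)c(C(C)C)c1OC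
F5 | step 3 | (R)-3-methylcyclohept-2-en-1-ol | O[C@H]1C=C(C)CCCC1
F6 | step 3 | tributyl{[(1R)-3-methylcyclohept-2-en-1-yl]oxymethyl}stannane | CCCC[Sn](CCCC)(CCCC)CO[C@H]1C=C(C)CCCC1
F7 | step 3 | (S)-(1-methylcyclohept-2-en-1-yl)methanol | OC[C@]1(C)C=CCCCC1
F8 | step 3 | 3-(hydroxymethyl)-3-methylcycloheptan-1-ol (C4 S; carbinol centre mixed) | OC[C@]1(C)CC(O)CCCC1
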